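The cyclohexenone ring is traced back to dimethyl squarate: ring atoms C1 (C=O), C2 and C3 (both OMe) and C4 (O) are the four squarate carbons, while C5 and C6, with the C6 methyl and the whole side chain, are the two sp2 carbons of an E-alkenyl metal added to one squarate carbonyl. After reduction to the trans-diol and silylation, the 1-alkenyl-1,4-bis(silyloxy)cyclobutene opens (conrotatory 4π, both oxygens outward) and recloses (disrotatory 6π) to the six-membered ring, setting C4/C5 cis in one operation; C6 follows by equilibration. The lactone stems from an L-glutamic-acid-derived butanolide; the ring's absolute configuration is selected by a catalyst-controlled final acetylation.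

Key step: step 15

Remark on numbering: C1–C6 are the cyclohexenone carbons of the target (C1 carbonyl, C4 acetoxy-bearing, C5 chain-bearing, C6 methyl-bearing); C1′–C8′ are the side-chain carbons counted from the ring.
Remark on mixtures: 25–27, 29, 30, F1 and F2 carry one lactone configuration but both ring configurations. Names and SMILES show the member that leads to 31 (the carbinol centre of 25 is left undefined). For 30 the accompanying member is its (4S,5S,6S) ring diastereomer; it carries no number of its own, is not acetylated in step 16 and is removed there as the unreacted alcohol.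
Assumption: the (R)-amidine catalyst of step 16 is taken as matched with the (4R)-carbinol, by analogy with (R)-1-alkenylcarbinols; if the sense were opposite, the (S)-catalyst would be used.

Step 1
Reactants: 1 1-(trimethylsilyl)propyne; 2 1-bromobut-2-yne
Product: 4 trimethyl(hepta-1,5-diyn-1-yl)silane, via silylpropargyllithium 3 (not isolated)
Conditions: n-BuLi, TMEDA, Et2O, −5 °C; then 2, −78 °C to rt
Reagents that add atoms: none
Why: Propargylic lithiation of 1 and SN2 alkylation of the silyl-capped propargyl anion by the primary propargylic bromide (propargyl anion alkylation) should give the 1,5-diyne, the silyl group steering attack to the remote carbon.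

Step 2
Reactants: 4 trimethyl(hepta-1,5-diyn-1-yl)silane
Product: 5 hepta-1,5-diyne
Conditions: K2CO3 (0.2 equiv), MeOH, rt
Reagents that add atoms: none
Why: Base-catalysed methanolysis of the alkynylsilane (protodesilylation) frees the terminal alkyne and leaves the internal one untouched.

Step 3
Reactants: 5 hepta-1,5-diyne
Product: 7 (2E)-3-methyloct-2-en-6-yn-1-ol, via alkenylalane 6 (not isolated)
Conditions: Me3Al, Cp2ZrCl2 (20 mol%), CH2Cl2, 0 °C to rt; then n-BuLi, THF, −78 °C; (CH2O)n, rt; aq. HCl
Reagents that add atoms: trimethylaluminium C[Al](C)C; formaldehyde (from paraformaldehyde) C=O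
Why: Negishi carboalumination adds methyl and aluminium syn across the terminal alkyne only (the internal alkyne is far slower), and hydroxymethylation of the derived aluminate with retention should give the E-trisubstituted allylic alcohol.

Step 4
Reactants: 7 (2E)-3-methyloct-2-en-6-yn-1-ol
Product: 8 tert-butyldimethyl{[(2E)-3-methyloct-2-en-6-yn-1-yl]oxy}silane
Conditions: TBSCl, imidazole, CH2Cl2, 0 °C to rt
Reagents that add atoms: tert-butyldimethylsilyl chloride CC(C)(C)[Si](C)(C)Cl
Why: Standard silylation masks the allylic alcohol against the organolithium of step 9.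

Step 5
Reactants: 8 silyl ether of the enynol
Product: 10 tert-butyl{[(2E,6E)-7-iodo-3-methylocta-2,6-dien-1-yl]oxy}dimethylsilane, via alkenylzirconocene chloride 9 (not isolated)
Conditions: Cp2Zr(H)Cl (1.5 equiv), THF, rt to 40 °C; then I2, 0 °C
Reagents that add atoms: iodine II
Why: syn-Hydrozirconation of the methyl-capped alkyne should place zirconium on the less hindered carbon next to methyl after equilibration with a slight excess of reagent, and iodinolysis with retention gives the E-alkenyl iodide (iodine trans to the chain); the minor regioisomer is removed by chromatography.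

Step 6
Reactants: 11 (5S)-5-[(trityloxy)methyl]oxolan-2-one
Product: 13 (3R,5S)-3-methyl-5-[(trityloxy)methyl]oxolan-2-one, via lithium enolate 12 (not isolated)
Conditions: LiN(i-Pr)2, THF, −78 °C; MeI, −78 °C
Reagents that add atoms: iodomethane CI
Why: Enolate alkylation under substrate control: methyl iodide approaches the lactone enolate anti to the bulky trityloxymethyl group, which should set the alpha-methyl trans to the purchased gamma-centre.

Step 7
Reactants: 13 (3R,5S)-3-methyl-5-[(trityloxy)methyl]oxolan-2-one
Product: 14 (3R,5S)-5-(hydroxymethyl)-3-methyloxolan-2-one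
Conditions: AcOH–H2O (4:1), 50 °C
Reagents that add atoms: none
Why: Mild acid solvolysis of the trityl ether through the trityl cation leaves the lactone and both stereocentres untouched.

Step 8
Reactants: 14 (3R,5S)-5-(hydroxymethyl)-3-methyloxolan-2-one
Product: 15 [(2S,4R)-4-methyl-5-oxooxolan-2-yl]methyl trifluoromethanesulfonate
Conditions: Tf2O, pyridine, CH2Cl2, −40 to 0 °C; used at once
Reagents that add atoms: triflic anhydride FC(F)(F)S(=O)(=O)OS(=O)(=O)C(F)(F)F
Why: Triflation of the primary alcohol gives an electrophile reactive enough for copper-catalysed substitution at low temperature, where the lactone carbonyl is not attacked.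

Step 9
Reactants: 10 (2E,6E)-alkenyl iodide; 15 lactone triflate
Product: 18 (3R,5S)-5-[(2E,6E)-8-(tert-butyldimethylsilyloxy)-2,6-dimethylocta-2,6-dien-1-yl]-3-methyloxolan-2-one, via alkenyllithium 16 (not isolated), via alkenylmagnesium bromide 17 (not isolated)
Conditions: t-BuLi (2 equiv), Et2O, −78 °C; MgBr2·OEt2; then CuBr·SMe2 (10 mol%), 15, THF, −78 to −20 °C
Reagents that add atoms: none
Why: Iodine–lithium exchange with retention of alkene geometry, transmetalation to magnesium and copper-catalysed SN2 displacement of the primary triflate should join C7′ to C8′ without touching either lactone stereocentre.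

Step 10
Reactants: 18 silyl-protected dienyl lactone
Product: 19 (3R,5S)-5-[(2E,6E)-8-bromo-2,6-dimethylocta-2,6-dien-1-yl]-3-methyloxolan-2-one
Conditions: Ph3PBr2, CH2Cl2, 0 °C to rt
Reagents that add atoms: dibromotriphenylphosphorane BrP(Br)(c1ccccc1)(c1ccccc1)c1ccccc1
Why: Dibromotriphenylphosphorane converts the allylic silyl ether directly into the primary allylic bromide (oxyphosphonium formation, then SN2 by bromide) with retention of the E geometry.

Step 11
Reactants: 19 allylic bromide; 20 propyne
Product: 21 (3R,5S)-5-[(2E,6E)-2,6-dimethylundeca-2,6-dien-9-yn-1-yl]-3-methyloxolan-2-one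
Conditions: propyne (excess), CuI (20 mol%), NaI (20 mol%), Cs2CO3, DMF, rt
Reagents that add atoms: none
Why: The copper acetylide formed from propyne under carbonate base should displace the primary allylic halide mainly at the alpha carbon (copper-mediated alkyne–allyl coupling), installing the skipped enyne without a basic organometallic that would attack the lactone.

Step 12
Reactants: 21 skipped enyne lactone; 22 dimethyl squarate (3,4-dimethoxycyclobut-3-ene-1,2-dione)
Product: 25 4-hydroxy-2,3-dimethoxy-4-{(2E,5E,9E)-6,10-dimethyl-11-[(2S,4R)-4-methyl-5-oxooxolan-2-yl]undeca-2,5,9-trien-2-yl}cyclobut-2-en-1-one, via alkenylzirconocene chloride 23 (not isolated), via alkenylmethylzinc 24 (not isolated)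
Conditions: Cp2Zr(H)Cl (1.3 equiv), CH2Cl2, rt; solvent changed to toluene; Me2Zn, −65 °C; 22, −65 to 0 °C; aq. NH4Cl
Reagents that add atoms: none
Why: syn-Hydrozirconation again puts the metal next to methyl and trans to the chain, and zirconium-to-zinc transmetalation gives an alkenylzinc that should add 1,2 to one of the two equivalent, strongly electrophilic squarate carbonyls (as such reagents do with alpha-keto esters) while the lactone stays inert; the new carbinol centre is formed in both configurations and is erased in step 15.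

Step 13
Reactants: 25 hydroxycyclobutenone
Product: 26 trans-1-alkenyl-2,3-dimethoxycyclobut-2-ene-1,4-diol (alkenyl group as in 25; hydroxyls on opposite faces)
Conditions: NaBH4, CeCl3·7H2O, MeOH–THF, −78 to −40 °C; cold neutral work-up
Reagents that add atoms: none
Why: Luche 1,2-reduction should deliver hydride to the carbonyl face anti to the bulky alkenyl group on the neighbouring quaternary carbon (the face of its hydroxyl), so the new hydroxyl ends up trans to the old one, as the double outward rotation in step 15 requires.

Step 14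
Reactants: 26 trans-diol
Product: 27 trans-1-alkenyl-2,3-dimethoxy-1,4-bis(trimethylsilyloxy)cyclobut-2-ene
Conditions: TMSOTf, Et3N, CH2Cl2, −78 °C; used at once
Reagents that add atoms: trimethylsilyl triflate C[Si](C)(C)OS(=O)(=O)C(F)(F)F
Why: Fast, base-buffered silylation at −78 °C caps both hydroxyls before the thermally labile trans-diol can ring-open, so that every later open-chain or cyclic enol is a silyl enol ether and cannot ketonise.

Step 15
Reactants: 27 bis(silyloxy)cyclobutene
Product: 30 (4R,5R,6R)-4-hydroxy-2,3-dimethoxy-6-methyl-5-{(2E,6E)-3,7-dimethyl-8-[(2S,4R)-4-methyl-5-oxooxolan-2-yl]octa-2,6-dien-1-yl}cyclohex-2-en-1-one, via hexatriene 28 (not isolated), via silyl dienol ether 29 (not isolated)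
Conditions: toluene, Et3N (0.2 equiv), rt to 80 °C; then 0.5 M HCl, THF, 0 °C; then DBU (0.2 equiv), CH2Cl2, rt
Reagents that add atoms: none
Why: Warming 27 should trigger a thermal conrotatory 4π ring opening in which both silyloxy groups rotate outward (donor torquoselectivity), giving hexatriene 28 with a Z enol ether terminus and the E-alkenyl unit turned inward across the central double bond; a thermal disrotatory 6π electrocyclization then joins the former cyclobutene CH(OTMS) carbon to the alkenyl CH carbon, so that the four-membered ring grows by two carbons into cyclohexadiene 29. The closest known reactions are the ring-opening/6π-electrocyclization cascades of 3-vinylcyclobutenes, of 4-alkenylcyclobutenones (Moore rearrangement) and of 1-alkenylcyclobutenols made from cyclobutenones and alkenyllithiums. The only ring closed is the six-membered carbocycle, by 6π electrocyclization forming the C4–C5 bond. C4 and C5 are created together, and the disrotatory motion of the Z,Z,E-triene places the two outward groups (C4 silyloxy, C5 chain) cis; C6 is created when the silyl dienol ether is hydrolysed and is equilibrated by DBU to the more stable trans-5,6 arrangement (equatorial methyl, no syn-axial clash with the pseudoaxial C4 oxygen). The step needs the both-outward torquoselectivity, which the trans-diol geometry from step 13 secures (a cis isomer would have to turn one oxygen inward and should stay behind at 80 °C), and the outward chain, which the syn-hydrozirconation of step 12 secures. All stereoisomers at the two cyclobutene centres converge on one relative configuration, but both absolute senses of the ring are formed, so 30 is expected as a mixture with its (4S,5S,6S) ring diastereomer, from which step 16 selects the (4R,5R,6R) member.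

Step 16
Reactants: 30 (4R,5R,6R)-hydroxy enone (as the mixture with its ring diastereomer obtained in step 15)
Product: 31 CNP0600606.1, (4R,5R,6R)-4-acetoxy-2,3-dimethoxy-6-methyl-5-{(2E,6E)-3,7-dimethyl-8-[(2S,4R)-4-methyl-5-oxooxolan-2-yl]octa-2,6-dien-1-yl}cyclohex-2-en-1-one
Conditions: Ac2O (0.55 equiv), (R)-7-chloro-2-phenyl-1,2-dihydroimidazo[1,2-a]quinoline (5 mol%), i-Pr2NEt, CHCl3, 0 °C; chromatography
Reagents that add atoms: acetic anhydride CC(=O)OC(C)=O
Why: Amidine-catalysed enantioselective acyl transfer (kinetic resolution of a secondary allylic alcohol) should acetylate the (4R)-carbinol, whose C3=C2 π-system and C5 alkyl flank match the fast-reacting (R)-1-alkenylcarbinol model, while the (4S,5S,6S) ring diastereomer stays as the alcohol and is separated by chromatography; at most half of the mixture can be converted, and no stereocentre is touched.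

Compound list
1 | 1-(trimethylsilyl)propyne | CC#C[Si](C)(C)C | starting material
2 | 1-bromobut-2-yne | CC#CCBr | starting material
3 | [3-(trimethylsilyl)prop-2-yn-1-yl]lithium | [Li]CC#C[Si](C)(C)C | intermediate
4 | trimethyl(hepta-1,5-diyn-1-yl)silane | CC#CCCC#C[Si](C)(C)C | intermediate
5 | hepta-1,5-diyne | CC#CCCC#C | intermediate
6 | dimethyl[(1E)-2-methylhept-1-en-5-yn-1-yl]alane | C[Al](C)/C=C(\C)CCC#CC | intermediate
7 | (2E)-3-methyloct-2-en-6-yn-1-ol | OC/C=C(\C)CCC#CC | intermediate
8 | tert-butyldimethyl{[(2E)-3-methyloct-2-en-6-yn-1-yl]oxy}silane | CC(C)(C)[Si](C)(C)OC/C=C(\C)CCC#CC | intermediate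
9 | chlorobis(cyclopentadienyl)[(2E,6E)-8-(tert-butyldimethylsilyloxy)-6-methylocta-2,6-dien-2-yl]zirconium | CC(C)(C)[Si](C)(C)OC/C=C(\C)CC/C=C(\C)[Zr](Cl)(C1C=CC=C1)C1C=CC=C1 | intermediate
10 | tert-butyl{[(2E,6E)-7-iodo-3-methylocta-2,6-dien-1-yl]oxy}dimethylsilane | CC(C)(C)[Si](C)(C)OC/C=C(\C)CC/C=C(\C)I | intermediate
11 | (5S)-5-[(trityloxy)methyl]oxolan-2-one | C(c1ccccc1)(c1ccccc1)(c1ccccc1)OC[C@@H]2CCC(=O)O2 | starting material
12 | lithium enolate of 11 | C(c1ccccc1)(c1ccccc1)(c1ccccc1)OC[C@@H]2CC=C(O[Li])O2 | intermediate
13 | (3R,5S)-3-methyl-5-[(trityloxy)methyl]oxolan-2-one | C(c1ccccc1)(c1ccccc1)(c1ccccc1)OC[C@@H]2C[C@@H](C)C(=O)O2 | intermediate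
14 | (3R,5S)-5-(hydroxymethyl)-3-methyloxolan-2-one | OC[C@@H]1C[C@@H](C)C(=O)O1 | intermediate
15 | [(2S,4R)-4-methyl-5-oxooxolan-2-yl]methyl trifluoromethanesulfonate | FC(F)(F)S(=O)(=O)OC[C@@H]1C[C@@H](C)C(=O)O1 | intermediate
16 | [(2Z,6E)-8-(tert-butyldimethylsilyloxy)-6-methylocta-2,6-dien-2-yl]lithium (lithium trans to the chain as in 9; the descriptor is Z only because lithium ranks below carbon) | CC(C)(C)[Si](C)(C)OC/C=C(\C)CC/C=C(\C)[Li] | intermediate
17 | [(2E,6E)-8-(tert-butyldimethylsilyloxy)-6-methylocta-2,6-dien-2-yl]magnesium bromide | CC(C)(C)[Si](C)(C)OC/C=C(\C)CC/C=C(\C)[Mg]Br | intermediate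
18 | (3R,5S)-5-[(2E,6E)-8-(tert-butyldimethylsilyloxy)-2,6-dimethylocta-2,6-dien-1-yl]-3-methyloxolan-2-one | CC(C)(C)[Si](C)(C)OC/C=C(\C)CC/C=C(\C)C[C@@H]1C[C@@H](C)C(=O)O1 | intermediate
19 | (3R,5S)-5-[(2E,6E)-8-bromo-2,6-dimethylocta-2,6-dien-1-yl]-3-methyloxolan-2-one | BrC/C=C(\C)CC/C=C(\C)C[C@@H]1C[C@@H](C)C(=O)O1 | intermediate
20 | propyne | CC#C | starting material
21 | (3R,5S)-5-[(2E,6E)-2,6-dimethylundeca-2,6-dien-9-yn-1-yl]-3-methyloxolan-2-one | CC#CC/C=C(\C)CC/C=C(\C)C[C@@H]1C[C@@H](C)C(=O)O1 | intermediate
22 | dimethyl squarate (3,4-dimethoxycyclobut-3-ene-1,2-dione) | COC1=C(OC)C(=O)C1=O | starting material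
23 | alkenylzirconocene chloride from 21 (zirconium on the methyl-bearing carbon, trans to the chain) | Cl[Zr](C1C=CC=C1)(C1C=CC=C1)/C(C)=C/C/C=C(\C)CC/C=C(\C)C[C@@H]2C[C@@H](C)C(=O)O2 | intermediate
24 | the corresponding alkenyl(methyl)zinc | C[Zn]/C(C)=C/C/C=C(\C)CC/C=C(\C)C[C@@H]1C[C@@H](C)C(=O)O1 | intermediate
25 | 4-hydroxy-2,3-dimethoxy-4-{(2E,5E,9E)-6,10-dimethyl-11-[(2S,4R)-4-methyl-5-oxooxolan-2-yl]undeca-2,5,9-trien-2-yl}cyclobut-2-en-1-one (both configurations at the carbinol carbon) | COC1=C(OC)C(O)(/C(C)=C/C/C=C(\C)CC/C=C(\C)C[C@@H]2C[C@@H](C)C(=O)O2)C1=O | intermediate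
26 | trans-1-alkenyl-2,3-dimethoxycyclobut-2-ene-1,4-diol, alkenyl as in 25 (drawn isomer; the isomer with both ring centres inverted accompanies it) | O[C@H]1C(OC)=C(OC)[C@@]1(O)/C(C)=C/C/C=C(\C)CC/C=C(\C)C[C@@H]2C[C@@H](C)C(=O)O2 | intermediate
27 | bis(trimethylsilyl) ether of 26 | C[Si](C)(C)O[C@H]1C(OC)=C(OC)[C@@]1(O[Si](C)(C)C)/C(C)=C/C/C=C(\C)CC/C=C(\C)C[C@@H]2C[C@@H](C)C(=O)O2 | intermediate
28 | hexatriene TMSO–CH=C(OMe)–C(OMe)=C(OTMS)–C(Me)=CH–CH2–chain (Z enol ether terminus; alkenyl cis to the C(OMe)=CH unit across the central double bond; E alkenyl) | C[Si](C)(C)O/C=C(OC)/C(OC)=C(O[Si](C)(C)C)\C(C)=C\C/C=C(\C)CC/C=C(\C)C[C@@H]1C[C@@H](C)C(=O)O1 | intermediate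
29 | cis-4,5-configured 2,3-dimethoxy-6-methyl-1,4-bis(trimethylsilyloxy)-5-(side chain)cyclohexa-1,3-diene (drawn ring isomer; its ring mirror form accompanies it) | COC1=C(OC)[C@H](O[Si](C)(C)C)[C@H](C/C=C(\C)CC/C=C(\C)C[C@@H]2C[C@@H](C)C(=O)O2)C(C)=C1O[Si](C)(C)C | intermediate
30 | (4R,5R,6R)-4-hydroxy-2,3-dimethoxy-6-methyl-5-{(2E,6E)-3,7-dimethyl-8-[(2S,4R)-4-methyl-5-oxooxolan-2-yl]octa-2,6-dien-1-yl}cyclohex-2-en-1-one (drawn ring isomer; its (4S,5S,6S) ring diastereomer accompanies it) | COC1=C(OC)[C@H](O)[C@H](C/C=C(\C)CC/C=C(\C)C[C@@H]2C[C@@H](C)C(=O)O2)[C@@H](C)C1=O | intermediate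
31 | CNP0600606.1, (4R,5R,6R)-4-acetoxy-2,3-dimethoxy-6-methyl-5-{(2E,6E)-3,7-dimethyl-8-[(2S,4R)-4-methyl-5-oxooxolan-2-yl]octa-2,6-dien-1-yl}cyclohex-2-en-1-one | COC1=C(OC)[C@H](OC(C)=O)[C@H](C/C=C(\C)CC/C=C(\C)C[C@@H]2C[C@@H](C)C(=O)O2)[C@@H](C)C1=O | target

Total step count: 16. Longest linear sequence: 13 steps (steps 1–5 and 9–16); the lactone branch (steps 6–8) joins at step 9.

Steps most likely to fail

Step 15. The silyl enol ether triene may hydrolyse or oligomerise before the slower 6π closure, and the cyclohexadiene may aromatise by loss of silanol at 80 °C. The fallback keeps the ring expansion but runs it as an anionic cascade at low temperature. It sets out from diol 26: selective silylation of the secondary hydroxyl (TBSOTf, 2,6-lutidine, CH2Cl2, −78 °C) should give the mono-silyl ether, trans-1-alkenyl-4-(tert-butyldimethylsilyloxy)-2,3-dimethoxycyclobut-2-en-1-ol F1. KN(SiMe3)2 (1.05 equiv, THF, −78 to 0 °C) then forms the tertiary alkoxide, whose oxy-anion-accelerated conrotatory opening (alkoxide and silyloxy both outward) and 6π closure should occur well below room temperature and end in an enolate that cannot eliminate. Quenching with NH4Cl and DBU equilibration should give the 4-silyloxy enone, (4R,5R,6R)-4-(tert-butyldimethylsilyloxy)-2,3-dimethoxy-6-methyl-5-(side chain)cyclohex-2-en-1-one F2 (with its ring diastereomer), and HF·pyridine (THF, 0 °C) comes back to 30, again as the mixture of ring diastereomers.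

Step 12. Transmetalation from zirconium to zinc may be incomplete, methyl transfer or conjugate addition–elimination at the squarate may compete with 1,2-addition, and excess Cp2Zr(H)Cl may partly reduce the lactone. The fallback sets out from enyne 21: hydrozirconation followed by iodine should give the alkenyl iodide, (3R,5S)-5-[(2E,6E,9E)-10-iodo-2,6-dimethylundeca-2,6,9-trien-1-yl]-3-methyloxolan-2-one F3, which is freed from its regioisomer by chromatography. CrCl2 with NiCl2 (1 mol%) in DMF–THF in the presence of 22 (Nozaki–Hiyama–Kishi alkenylation, which leaves lactones alone) should then add the alkenylchromium species to one squarate carbonyl and come back to 25.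

Step 16. The selectivity of the acyl transfer may be low on this hindered carbinol, whose C4 hydroxyl is flanked by an enol ether carbon and a cis C5 substituent, so the acetate would be contaminated with the acetate of the (4S,5S,6S) ring diastereomer. The fallback sets out from 30 as the mixture obtained in step 15: the two ring diastereomers are separated by preparative HPLC on a chiral stationary phase, and the pure (4R,5R,6R) alcohol 30 is acetylated without selection (Ac2O, pyridine, DMAP, CH2Cl2, 0 °C) to come back to 31; this makes no new compound (F0).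

Further compounds
F1 | step 15 | trans-1-alkenyl-4-(tert-butyldimethylsilyloxy)-2,3-dimethoxycyclobut-2-en-1-ol (alkenyl as in 25) | CC(C)(C)[Si](C)(C)O[C@H]1C(OC)=C(OC)[C@@]1(O)/C(C)=C/C/C=C(\C)CC/C=C(\C)C[C@@H]2C[C@@H](C)C(=O)O2
F2 | step 15 | (4R,5R,6R)-4-(tert-butyldimethylsilyloxy)-2,3-dimethoxy-6-methyl-5-{(2E,6E)-3,7-dimethyl-8-[(2S,4R)-4-methyl-5-oxooxolan-2-yl]octa-2,6-dien-1-yl}cyclohex-2-en-1-one | COC1=C(OC)[C@H](O[Si](C)(C)C(C)(C)C)[C@H](C/C=C(\C)CC/C=C(\C)C[C@@H]2C[C@@H](C)C(=O)O2)[C@@H](C)C1=O
F3 | step 12 | (3R,5S)-5-[(2E,6E,9E)-10-iodo-2,6-dimethylundeca-2,6,9-trien-1-yl]-3-methyloxolan-2-one | I/C(C)=C/C/C=C(\C)CC/C=C(\C)C[C@@H]1C[C@@H](C)C(=O)O1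
F0 | step 16 | none | none
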